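**Retrosynthetic overview**

1. Target: 19(R)-hydroxy-PGF1α, which has one ring (cyclopentane C8–C12, prostanoic acid numbering). Endgame: ester hydrolysis and desilylation; 9α-OH by hindered-hydride reduction of a C9 ketone; 11α-OH by conjugate borylation/oxidation of a 9-oxo-10-ene, anti to the C12 chain.
2. The cyclopentenone is unmasked from a 9-nitrocyclopent-9-ene (deconjugation and oxidative Nef reaction). The C13–C20 chain is attached to a C13 formyl group by Horner–Wadsworth–Emmons olefination, and the C15 ketone is reduced under reagent control. C19 comes from (R)-butane-1,3-diol.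
3. Ring formation (the only ring, step 7): butanedial and methyl (E)-9-nitronon-8-enoate are joined by an amine-catalysed Michael addition (C8–C12), and the ring is then closed by an intramolecular Henry reaction between C9 and C10.
4. Enabling feature: C10 is the only unsubstituted carbon of the cyclopentane and lies between the two carbinol carbons C9 and C11. It can therefore enter as a free formyl carbon whose oxygen is later relocated to C11 through the enone. C9, next to the chain-bearing C8, can carry a nitro group as a carbanion-stabilising latent ketone. The trans C8/C12 pair comes from the catalyst (C8) and from an epimerisable formyl-bearing C12.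

Key step: step 7

Remark: positions are given in prostanoic acid numbering (C1 = carboxyl carbon, ring = C8 to C12, C20 = methyl) and TBS = tert-butyldimethylsilyl; the configuration at C9 and C10 of 16 and 17 has no consequence (both centres are erased in steps 9 to 12) and is drawn as the all-trans arrangement expected under thermodynamic control.

**Route**

Step 1
Reactants: 1 (Z)-cyclooctene
Product: 3 methyl 8-oxooctanoate, via methoxy hydroperoxide 2 (not isolated)
Conditions: O3, CH2Cl2/MeOH, NaHCO3, −78 °C; then Ac2O, Et3N, CH2Cl2, 0 °C to rt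
Reagents that add atoms: ozone [O-][O+]=O; methanol CO
Why: Ozonolysis in the presence of methanol traps the carbonyl oxide as an α-methoxy hydroperoxide, and acetylation followed by base-induced loss of acetate turns that terminus into the methyl ester while the other stays an aldehyde (unsymmetrical ozonolytic cleavage of a cycloalkene); no stereocentre is involved.

Step 2
Reactants: 3 methyl 8-oxooctanoate; 4 nitromethane
Product: 6 methyl (E)-9-nitronon-8-enoate, via nitro alcohol 5 (not isolated)
Conditions: 4 (5 equiv), t-BuOK (10 mol %), THF/t-BuOH, 0 °C; then MsCl, Et3N, CH2Cl2, 0 °C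
Reagents that add atoms: none
Why: A base-catalysed Henry addition followed by mesylation and E1cB elimination should give the conjugated nitroalkene as the thermodynamically preferred E isomer.

Step 3
Reactants: 7 (R)-butane-1,3-diol
Product: 8 (R)-4-iodobutan-2-ol
Conditions: PPh3, I2, imidazole, CH2Cl2, 0 °C
Reagents that add atoms: iodine II
Why: Appel-type iodination should be selective for the less hindered primary hydroxyl of the 1,3-diol and does not touch the C–O bond of the stereocentre (the later C19).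

Step 4
Reactants: 8 (R)-4-iodobutan-2-ol
Product: 9 (R)-tert-butyl[(4-iodobutan-2-yl)oxy]dimethylsilane
Conditions: t-BuMe2SiOTf, 2,6-lutidine, CH2Cl2, −78 to 0 °C
Reagents that add atoms: tert-butyldimethylsilyl trifluoromethanesulfonate CC(C)(C)[Si](C)(C)OS(=O)(=O)C(F)(F)F
Why: O-Silylation with the silyl triflate and a hindered base is fast at low temperature, avoids N-alkylation of a nucleophilic base by the primary iodide and leaves the stereocentre untouched.

Step 5
Reactants: 9 (R)-tert-butyl[(4-iodobutan-2-yl)oxy]dimethylsilane; 10 dimethyl (2-oxopropyl)phosphonate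
Product: 12 dimethyl [(6R)-6-(TBSO)-2-oxoheptyl]phosphonate, via dianion 11 (not isolated)
Conditions: 10, LiN(i-Pr)2 (2.1 equiv), THF, −78 to 0 °C; then 9, 0 °C to rt; aq. NH4Cl
Reagents that add atoms: none
Why: Double deprotonation gives the 1,3-dianion, whose terminal (γ) carbanion is the more nucleophilic site and is alkylated by the primary iodide (γ-alkylation of a β-keto phosphonate dianion), completing C14–C20 with C19 unchanged.

Step 6
Reactants: 13 2,5-dimethoxytetrahydrofuran
Product: 14 butanedial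
Conditions: H2O, 90 °C; distillation
Reagents that add atoms: water O
Why: Hydrolysis of the cyclic bis-acetal in hot water, driven by distilling off methanol, should liberate butanedial, which is used freshly distilled because it oligomerises on standing.

Step 7
Reactants: 14 butanedial; 6 methyl (E)-9-nitronon-8-enoate
Product: 16 methyl 7-[(1R,2S,4S,5S)-2-formyl-4-hydroxy-5-nitrocyclopentyl]heptanoate, via Michael adduct 15 (not isolated)
Conditions: (S)-2-[diphenyl(trimethylsilyloxy)methyl]pyrrolidine (10 mol %), 4-nitrophenol (10 mol %), 14 (2 equiv), MeCN, 0 °C to rt; then i-Pr2NEt, 0 °C to rt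
Reagents that add atoms: none
Why: The pyrrolidine catalyst condenses with one formyl group of 14 to give an E-enamine with one face shielded by the CPh2OSiMe3 group, so that C12 adds to C8 of nitroalkene 6 through the usual syn-selective open transition state and fixes C8 as R in adduct 15; i-Pr2NEt then generates the C9 nitronate, which attacks the remote formyl carbon C10 in an intramolecular Henry (nitro-aldol) reaction. The closest known reaction type is the amine-catalysed Michael/Henry formal (3+2) annulation of butanedial with nitroalkenes. The cyclopentane (C8–C12) closes in the 5-exo-trig mode, whereas attack on the other formyl group would give a four-membered ring and should not compete. C8 is controlled by the catalyst; C12, which is α to the formyl group and is formed with the opposite sense in 15, should equilibrate under the amine base to the arrangement trans to the C8 chain; C9 and C10 arise under thermodynamic control and are both erased later. The step needs cross-selectivity for enamine addition to 6 over self-aldol reaction of 14, which the high electrophilicity of the nitroalkene, the excess of 14 and the weak acid co-catalyst should secure, and it needs C9 to be the only carbon nucleophile in the ring closure, which the much higher acidity of the nitroalkane secures.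

Step 8
Reactants: 16 methyl 7-[(1R,2S,4S,5S)-2-formyl-4-hydroxy-5-nitrocyclopentyl]heptanoate; 12 dimethyl [(6R)-6-(TBSO)-2-oxoheptyl]phosphonate
Product: 17 methyl 7-[(1R,2R,4S,5S)-4-hydroxy-5-nitro-2-[(1E,7R)-3-oxo-7-(TBSO)oct-1-en-1-yl]cyclopentyl]heptanoate
Conditions: LiCl, i-Pr2NEt, MeCN, 0 °C to rt
Reagents that add atoms: none
Why: A Horner–Wadsworth–Emmons olefination under the mild LiCl/amine (Masamune–Roush) conditions tolerates the β-nitro alcohol and the epimerisable aldehyde, should give the E-enone and fixes the trans C12 configuration.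

Step 9
Reactants: 17 (the hydroxy nitro enone)
Product: 18 methyl 7-[(1R,5R)-2-nitro-5-[(1E,7R)-3-oxo-7-(TBSO)oct-1-en-1-yl]cyclopent-2-en-1-yl]heptanoate
Conditions: MsCl, Et3N, CH2Cl2, −20 to 0 °C
Reagents that add atoms: none
Why: Mesylation of the β-nitro alcohol and E1cB loss of methanesulfonate, driven by the acidity of the C9–H next to the nitro group, should give the conjugated nitroalkene and erases the stereocentres at C9 and C10.

Step 10
Reactants: 18 (the nitroalkene enone)
Product: 19 methyl 7-[(1R,5R)-5-[(1E,3S,7R)-3-hydroxy-7-(TBSO)oct-1-en-1-yl]-2-nitrocyclopent-2-en-1-yl]heptanoate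
Conditions: (−)-Ipc2BCl, THF, −40 to −20 °C; then CH3CHO; aq. NaHCO3
Reagents that add atoms: none
Why: Reagent-controlled reduction by (−)-Ipc2BCl, which transfers a β-hydride through a boat-like six-membered transition state with the alkenyl group as the large substituent, should give the 15S allylic alcohol (asymmetric ketone reduction with an isopinocampheylborane) and leave the nitroalkene, ester and silyl ether untouched.

Step 11
Reactants: 19 (the nitroalkene allylic alcohol)
Product: 21 methyl 7-[(1R,2S)-2-[(1E,3S,7R)-3-hydroxy-7-(TBSO)oct-1-en-1-yl]-5-oxocyclopent-3-en-1-yl]heptanoate, via allyl nitronate 20 (not isolated)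
Conditions: DABCO (1,4-diazabicyclo[2.2.2]octane), O2 (1 atm), MeCN, rt
Reagents that add atoms: dioxygen O=O
Why: DABCO removes a C11 proton of the nitroalkene to give the delocalised allyl nitronate 20, which is oxidised at C9 by O2 with loss of nitrite (base-mediated oxidative Nef reaction), so that the carbonyl appears at C9 in conjugation with the new C10=C11 bond while C8 and C12 are unaffected.

Step 12
Reactants: 21 (the cyclopentenone)
Product: 23 methyl 7-[(1R,2R,3R)-3-hydroxy-2-[(1E,3S,7R)-3-hydroxy-7-(TBSO)oct-1-en-1-yl]-5-oxocyclopentyl]heptanoate, via boryl ketone 22 (not isolated)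
Conditions: B2pin2, CuCl (5 mol %), NaOt-Bu (10 mol %), bis[2-(diphenylphosphino)phenyl] ether (5 mol %), MeOH, THF, rt; then NaBO3·4H2O, THF/H2O, 0 °C to rt
Reagents that add atoms: sodium perborate [Na+].[O-]OB=O; bis(pinacolato)diboron CC1(C)OB(OC1(C)C)B1OC(C)(C)C(C)(C)O1 (boron is present only in 22)
Why: A boryl-copper species adds to C11 of the enone anti to the neighbouring C12 chain (copper-catalysed conjugate borylation, with protonation at C10 by MeOH), and perborate oxidation replaces boron by hydroxyl with retention, which sets C11 as the 11α (R) carbinol.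

Step 13
Reactants: 23 (the 11,15-diol ketone)
Product: 24 methyl 7-[(1R,2R,3R)-2-[(1E,3S,7R)-3,7-bis(TBSO)oct-1-en-1-yl]-5-oxo-3-(TBSO)cyclopentyl]heptanoate
Conditions: t-BuMe2SiCl, imidazole, DMF, rt
Reagents that add atoms: tert-butyldimethylsilyl chloride CC(C)(C)[Si](C)(C)Cl
Why: Imidazole-promoted O-silylation protects both secondary alcohols under conditions mild enough to avoid β-elimination of the 11-oxygen, and the bulky 11α-silyloxy group reinforces the facial bias needed in the next step.

Step 14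
Reactants: 24 (the tris-silyl ketone)
Product: 25 methyl 7-[(1R,2R,3R,5S)-2-[(1E,3S,7R)-3,7-bis(TBSO)oct-1-en-1-yl]-5-hydroxy-3-(TBSO)cyclopentyl]heptanoate
Conditions: LiBH(s-Bu)3, THF, −78 °C; aq. NH4Cl
Reagents that add atoms: none
Why: The bulky hydride should attack the C9 carbonyl from the β face, away from the adjacent α-oriented C8 chain and the 11α-silyloxy group, giving the 9α (S) alcohol (substrate-controlled reduction of a substituted cyclopentanone).

Step 15
Reactants: 25 (the tris-silyl 9α-alcohol)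
Product: 26 methyl 7-[(1R,2R,3R,5S)-2-[(1E,3S,7R)-3,7-dihydroxyoct-1-en-1-yl]-3,5-dihydroxycyclopentyl]heptanoate
Conditions: HF·pyridine, THF, 0 °C to rt
Reagents that add atoms: none
Why: Fluoride-mediated cleavage of the three Si–O bonds (desilylation) leaves the ester, the allylic alcohol and all stereocentres unchanged.

Step 16
Reactants: 26 (the tetrol methyl ester)
Product: 27 7-[(1R,2R,3R,5S)-2-[(1E,3S,7R)-3,7-dihydroxyoct-1-en-1-yl]-3,5-dihydroxycyclopentyl]heptanoic acid
Conditions: LiOH·H2O, THF/H2O, rt; then aq. HCl to pH 4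
Reagents that add atoms: lithium hydroxide [Li+].[OH-]
Why: Saponification of the methyl ester followed by mild acidification, under which the tetrol acid is stable, should give the target.

**Compound list**

1 | (Z)-cyclooctene | C1CCC/C=C\CC1 | starting material
2 | 8-hydroperoxy-8-methoxyoctanal (racemic) | O=CCCCCCCC(OC)OO | intermediate
3 | methyl 8-oxooctanoate | COC(=O)CCCCCCC=O | intermediate
4 | nitromethane | C[N+](=O)[O-] | starting material
5 | methyl 8-hydroxy-9-nitrononanoate (racemic) | COC(=O)CCCCCCC(O)C[N+](=O)[O-] | intermediate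
6 | methyl (E)-9-nitronon-8-enoate | COC(=O)CCCCCC/C=C/[N+](=O)[O-] | intermediate
7 | (R)-butane-1,3-diol | C[C@@H](O)CCO | starting material
8 | (R)-4-iodobutan-2-ol | C[C@@H](O)CCI | intermediate
9 | (R)-tert-butyl[(4-iodobutan-2-yl)oxy]dimethylsilane | C[C@@H](O[Si](C)(C)C(C)(C)C)CCI | intermediate
10 | dimethyl (2-oxopropyl)phosphonate | COP(=O)(OC)CC(C)=O | starting material
11 | dilithium 1,3-dianion of dimethyl (2-oxopropyl)phosphonate | [Li+].[Li+].COP(=O)(OC)[CH-]C(=O)[CH2-] | intermediate
12 | dimethyl [(6R)-6-{[tert-butyl(dimethyl)silyl]oxy}-2-oxoheptyl]phosphonate | COP(=O)(OC)CC(=O)CCC[C@@H](C)O[Si](C)(C)C(C)(C)C | intermediate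
13 | 2,5-dimethoxytetrahydrofuran (cis/trans mixture) | COC1CCC(OC)O1 | starting material
14 | butanedial (succinaldehyde) | O=CCCC=O | intermediate
15 | methyl (8R,9R)-9-formyl-8-(nitromethyl)-11-oxoundecanoate | O=CC[C@@H](C=O)[C@H](C[N+](=O)[O-])CCCCCCC(=O)OC | intermediate
16 | methyl 7-[(1R,2S,4S,5S)-2-formyl-4-hydroxy-5-nitrocyclopentyl]heptanoate | O=C[C@@H]1[C@@H](CCCCCCC(=O)OC)[C@H]([N+](=O)[O-])[C@@H](O)C1 | intermediate
17 | methyl 7-[(1R,2R,4S,5S)-4-hydroxy-5-nitro-2-[(1E,7R)-3-oxo-7-(TBSO)oct-1-en-1-yl]cyclopentyl]heptanoate | C[C@@H](O[Si](C)(C)C(C)(C)C)CCCC(=O)/C=C/[C@@H]1[C@@H](CCCCCCC(=O)OC)[C@H]([N+](=O)[O-])[C@@H](O)C1 | intermediate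
18 | methyl 7-[(1R,5R)-2-nitro-5-[(1E,7R)-3-oxo-7-(TBSO)oct-1-en-1-yl]cyclopent-2-en-1-yl]heptanoate | C[C@@H](O[Si](C)(C)C(C)(C)C)CCCC(=O)/C=C/[C@@H]1[C@@H](CCCCCCC(=O)OC)C([N+](=O)[O-])=CC1 | intermediate
19 | methyl 7-[(1R,5R)-5-[(1E,3S,7R)-3-hydroxy-7-(TBSO)oct-1-en-1-yl]-2-nitrocyclopent-2-en-1-yl]heptanoate | C[C@@H](O[Si](C)(C)C(C)(C)C)CCC[C@H](O)/C=C/[C@@H]1[C@@H](CCCCCCC(=O)OC)C([N+](=O)[O-])=CC1 | intermediate
20 | 1,4-diazabicyclo[2.2.2]octan-1-ium salt of the C9 nitronate of 19 (C10=C11 double bond; C8, C12, C15, C19 as in 19) | C[C@@H](O[Si](C)(C)C(C)(C)C)CCC[C@H](O)/C=C/[C@@H]1[C@@H](CCCCCCC(=O)OC)C(=[N+]([O-])[O-])C=C1.C1C[NH+]2CCN1CC2 | intermediate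
21 | methyl 7-[(1R,2S)-2-[(1E,3S,7R)-3-hydroxy-7-(TBSO)oct-1-en-1-yl]-5-oxocyclopent-3-en-1-yl]heptanoate | C[C@@H](O[Si](C)(C)C(C)(C)C)CCC[C@H](O)/C=C/[C@@H]1[C@@H](CCCCCCC(=O)OC)C(=O)C=C1 | intermediate
22 | methyl 7-[(1R,2R,3R)-2-[(1E,3S,7R)-3-hydroxy-7-(TBSO)oct-1-en-1-yl]-5-oxo-3-(4,4,5,5-tetramethyl-1,3,2-dioxaborolan-2-yl)cyclopentyl]heptanoate | C[C@@H](O[Si](C)(C)C(C)(C)C)CCC[C@H](O)/C=C/[C@@H]1[C@@H](CCCCCCC(=O)OC)C(=O)C[C@H]1B2OC(C)(C)C(C)(C)O2 | intermediate
23 | methyl 7-[(1R,2R,3R)-3-hydroxy-2-[(1E,3S,7R)-3-hydroxy-7-(TBSO)oct-1-en-1-yl]-5-oxocyclopentyl]heptanoate | C[C@@H](O[Si](C)(C)C(C)(C)C)CCC[C@H](O)/C=C/[C@@H]1[C@@H](CCCCCCC(=O)OC)C(=O)C[C@H]1O | intermediate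
24 | methyl 7-[(1R,2R,3R)-2-[(1E,3S,7R)-3,7-bis(TBSO)oct-1-en-1-yl]-5-oxo-3-(TBSO)cyclopentyl]heptanoate | C[C@@H](O[Si](C)(C)C(C)(C)C)CCC[C@H](O[Si](C)(C)C(C)(C)C)/C=C/[C@@H]1[C@@H](CCCCCCC(=O)OC)C(=O)C[C@H]1O[Si](C)(C)C(C)(C)C | intermediate
25 | methyl 7-[(1R,2R,3R,5S)-2-[(1E,3S,7R)-3,7-bis(TBSO)oct-1-en-1-yl]-5-hydroxy-3-(TBSO)cyclopentyl]heptanoate | C[C@@H](O[Si](C)(C)C(C)(C)C)CCC[C@H](O[Si](C)(C)C(C)(C)C)/C=C/[C@@H]1[C@@H](CCCCCCC(=O)OC)[C@@H](O)C[C@H]1O[Si](C)(C)C(C)(C)C | intermediate
26 | methyl 7-[(1R,2R,3R,5S)-2-[(1E,3S,7R)-3,7-dihydroxyoct-1-en-1-yl]-3,5-dihydroxycyclopentyl]heptanoate | C[C@@H](O)CCC[C@H](O)/C=C/[C@@H]1[C@@H](CCCCCCC(=O)OC)[C@@H](O)C[C@H]1O | intermediate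
27 | 7-[(1R,2R,3R,5S)-2-[(1E,3S,7R)-3,7-dihydroxyoct-1-en-1-yl]-3,5-dihydroxycyclopentyl]heptanoic acid (19(R)-hydroxy-PGF1α) | C[C@@H](O)CCC[C@H](O)/C=C/[C@@H]1[C@@H](CCCCCCC(=O)O)[C@@H](O)C[C@H]1O | target

**Step count and risks**

Total step count: 16. Longest linear sequence: 12 steps (steps 1, 2 and 7 to 16).

Steps most likely to fail, with fallbacks:

Step 7. Self-aldol oligomerisation of butanedial under amine catalysis may outrun the Michael addition, or trapping may occur before C12 has equilibrated. The fallback sets out from 6 and returns at 16. The stable, commercial monoaldehyde pent-4-enal replaces 14 in the same enamine-catalysed Michael addition to 6 and should give methyl (8R,9R)-9-formyl-8-(nitromethyl)dodec-11-enoate F1. Ozonolysis of the terminal alkene of F1 (O3, CH2Cl2, −78 °C; Me2S) then unveils the C10 formyl group only after the C8–C12 bond is in place and gives dialdehyde 15. Treating 15 at once with i-Pr2NEt should close C9–C10, equilibrate C12 and deliver 16.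

Step 11. The amine base may move the ring double bond beyond C10=C11 into conjugation with C8/C12 or epimerise C8, or oxygen transfer to the nitronate may stall. The fallback sets out from 19 and returns at 21.
- NaBH4 (THF/EtOH, 0 °C) should reduce the nitroalkene conjugatively to methyl 7-[(1R,2R)-2-[(1E,3S,7R)-3-hydroxy-7-(TBSO)oct-1-en-1-yl]-5-nitrocyclopentyl]heptanoate F2 (C9 epimers, of no consequence).
- A reductive Nef reaction (NaOMe, MeOH; then buffered aqueous TiCl3) should give the saturated ketone methyl 7-[(1R,2R)-2-[(1E,3S,7R)-3-hydroxy-7-(TBSO)oct-1-en-1-yl]-5-oxocyclopentyl]heptanoate F3.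
- Kinetic enolisation towards the unsubstituted C10 with LiN(i-Pr)2 in the presence of Me3SiCl (THF, −78 °C) should give the silyl enol ether methyl 7-[(1R,5R)-5-[(1E,3S,7R)-7-(TBSO)-3-(trimethylsilyloxy)oct-1-en-1-yl]-2-(trimethylsilyloxy)cyclopent-2-en-1-yl]heptanoate F4, in which the C15 hydroxyl is silylated as well.
- Saegusa–Ito dehydrogenation with Pd(OAc)2 in MeCN should give methyl 7-[(1R,2S)-2-[(1E,3S,7R)-7-(TBSO)-3-(trimethylsilyloxy)oct-1-en-1-yl]-5-oxocyclopent-3-en-1-yl]heptanoate F5.
- K2CO3 in MeOH removes the C15 trimethylsilyl ether to give 21.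

Step 12. Facial selectivity of boryl transfer to C11 may be insufficient, or the 11-oxygen may undergo β-elimination during the basic oxidative work-up. The fallback sets out from 21 and returns at 23. Nucleophilic epoxidation of the enone (H2O2, catalytic NaOH, MeOH, −30 °C), which attacks C11 anti to the C12 chain, should give methyl (13E,15S,19R)-10α,11α-epoxy-15-hydroxy-9-oxo-19-(TBSO)prost-13-en-1-oate F6. Reductive opening of the C10–O bond with SmI2 (THF/MeOH, −78 °C) should then give the β-hydroxy ketone 23.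

Further compounds
F1 | step 7 | methyl (8R,9R)-9-formyl-8-(nitromethyl)dodec-11-enoate | C=CC[C@@H](C=O)[C@H](C[N+](=O)[O-])CCCCCCC(=O)OC
F2 | step 11 | methyl 7-[(1R,2R)-2-[(1E,3S,7R)-3-hydroxy-7-(TBSO)oct-1-en-1-yl]-5-nitrocyclopentyl]heptanoate (C5 epimers) | C[C@@H](O[Si](C)(C)C(C)(C)C)CCC[C@H](O)/C=C/[C@@H]1[C@@H](CCCCCCC(=O)OC)C([N+](=O)[O-])CC1
F3 | step 11 | methyl 7-[(1R,2R)-2-[(1E,3S,7R)-3-hydroxy-7-(TBSO)oct-1-en-1-yl]-5-oxocyclopentyl]heptanoate | C[C@@H](O[Si](C)(C)C(C)(C)C)CCC[C@H](O)/C=C/[C@@H]1[C@@H](CCCCCCC(=O)OC)C(=O)CC1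
F4 | step 11 | methyl 7-[(1R,5R)-5-[(1E,3S,7R)-7-(TBSO)-3-(trimethylsilyloxy)oct-1-en-1-yl]-2-(trimethylsilyloxy)cyclopent-2-en-1-yl]heptanoate | C[C@@H](O[Si](C)(C)C(C)(C)C)CCC[C@H](O[Si](C)(C)C)/C=C/[C@@H]1[C@@H](CCCCCCC(=O)OC)C(O[Si](C)(C)C)=CC1
F5 | step 11 | methyl 7-[(1R,2S)-2-[(1E,3S,7R)-7-(TBSO)-3-(trimethylsilyloxy)oct-1-en-1-yl]-5-oxocyclopent-3-en-1-yl]heptanoate | C[C@@H](O[Si](C)(C)C(C)(C)C)CCC[C@H](O[Si](C)(C)C)/C=C/[C@@H]1[C@@H](CCCCCCC(=O)OC)C(=O)C=C1
F6 | step 12 | methyl (13E,15S,19R)-10α,11α-epoxy-15-hydroxy-9-oxo-19-(TBSO)prost-13-en-1-oate | C[C@@H](O[Si](C)(C)C(C)(C)C)CCC[C@H](O)/C=C/[C@@H]1[C@@H](CCCCCCC(=O)OC)C(=O)[C@@H]2[C@H]1O2
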